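**Plan**
- The target is read as the trans-(1R,2R) 1-(2-pyranon-3-yl)-1,2-dihydronaphthalene: an aryl-dihydronaphthalene lignan of the caffeic acid dimer type whose pendant catechol is replaced by a 6-carboxy-2-pyranone.
- Retrosynthesis: the racemate is parted last; before that, C3=C4 and C8a–C1 of the carbocycle are cut together (formal [3+3]) to 3,4-dihydroxybenzaldehyde and a pyranonylidene succinic half-ester; the pyranone C3–CH bond is then cut (Heck) to a pyranonyl triflate and 1-methyl itaconate; the pyranone goes back to mucic acid.
- Forward order: pyranone ring from mucic acid, side chain by Heck coupling, carbocycle last in a one-flask aldol / dehydration / ring-closure cascade that also frees both acids and the catechol.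
- Enabling feature: in the 2,3-bis(alkylidene)succinate the atoms C8a=C4a–C4=C3–C2=C1 form a 1-aryl-hexatriene. C8a is para to the C6 oxygen (donor end); C1 is the beta-carbon of the C2 methyl acrylate and carries the electron-poor pyranone ring (acceptor end); C4 is benzylic and para to the C7 oxygen, so the aldol oxygen can leave through a quinone-methide-type cation, echoing the presumed biosynthesis.
- Stereochemistry: the C1/C2 trans relationship comes from thermodynamically backed protonation at C2 during ring closure; the absolute configuration comes from resolution of the racemic acid on a chiral anion-exchange phase.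
- Protecting groups: one tert-butyl ester only, shed in the key step; phenols and acids are silylated only in situ.

Key step: step 7

Remark: in the given SMILES the C1 pyranone and the C2 ester lie on opposite faces of the ring; because the pyranone outranks C8a at C1, this trans isomer is (1R,2R).

Step 1
Reactants: 1 mucic acid (galactaric acid)
Product: 2 3-acetoxy-2-oxo-2H-pyran-6-carboxylic acid
Conditions: Ac2O, KOAc (cat.), 100 °C; then cold 2 M HCl
Reagents that add atoms: acetic anhydride, CC(=O)OC(C)=O
Why: Acetic anhydride with acetate effects the established threefold dehydration and lactonisation of the aldaric acid to the 3-hydroxy-2-pyranone-6-carboxylic acid core (elimination/lactonisation cascade) and acetylates its enol, which should give 2 after acidification.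

Step 2
Reactants: 2 3-acetoxy-2-oxo-2H-pyran-6-carboxylic acid
Product: 3 3-hydroxy-2-oxo-2H-pyran-6-carboxylic acid
Conditions: 6 M HCl, 90 °C
Reagents that add atoms: none
Why: Acid-catalysed hydrolysis of the enol acetate should free the 3-hydroxyl, while the pyranone ring and the carboxylic acid (which decarboxylates only at far higher temperature) stay intact.

Step 3
Reactants: 3 3-hydroxy-2-oxo-2H-pyran-6-carboxylic acid
Product: 4 tert-butyl 3-hydroxy-2-oxo-2H-pyran-6-carboxylate
Conditions: Cl3CC(=NH)OtBu (2 equiv), THF/cyclohexane, rt
Reagents that add atoms: tert-butyl 2,2,2-trichloroacetimidate, CC(C)(C)OC(=N)C(Cl)(Cl)Cl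
Why: Trichloroacetimidate esterification: the strongly acidic carboxyl protonates the imidate and takes up the tert-butyl group, whereas the much less acidic enolic hydroxyl should stay free in the absence of an added acid catalyst.

Step 4
Reactants: 4 tert-butyl 3-hydroxy-2-oxo-2H-pyran-6-carboxylate
Product: 5 tert-butyl 2-oxo-3-{[(trifluoromethyl)sulfonyl]oxy}-2H-pyran-6-carboxylate
Conditions: Tf2O, pyridine, CH2Cl2, −20 to 0 °C
Reagents that add atoms: trifluoromethanesulfonic anhydride, O=S(=O)(OS(=O)(=O)C(F)(F)F)C(F)(F)F
Why: O-Triflation of the enolic hydroxyl (enol triflate formation) should turn C3 of the pyranone into a pseudohalide for palladium coupling; the tert-butyl ester tolerates the buffered conditions.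

Step 5
Reactants: 6 dimethyl itaconate
Product: 7 3-(methoxycarbonyl)but-3-enoic acid (1-methyl hydrogen itaconate)
Conditions: LiOH·H2O (1.0 equiv), THF/H2O, 0 °C; then 1 M HCl
Reagents that add atoms: lithium hydroxide, [Li+].[OH-]
Why: Regioselective saponification (monohydrolysis of a diester): hydroxide should attack the saturated, unhindered ester in preference to the conjugated acrylate ester, and the low temperature limits base-induced migration of the exocyclic double bond.

Step 6
Reactants: 5 tert-butyl 2-oxo-3-{[(trifluoromethyl)sulfonyl]oxy}-2H-pyran-6-carboxylate; 7 3-(methoxycarbonyl)but-3-enoic acid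
Product: 8 (3E)-4-[6-(tert-butoxycarbonyl)-2-oxo-2H-pyran-3-yl]-3-(methoxycarbonyl)but-3-enoic acid
Conditions: Pd(OAc)2 (5 mol %), PPh3 (10 mol %), Et3N (3 equiv), DMF, 70 °C
Reagents that add atoms: none
Why: Mizoroki–Heck reaction: the pyranonyl palladium species adds to the CH2 terminus of the itaconate, and syn beta-hydride elimination towards the new CH should give the conjugated (E)-alkylidene succinate (pyranone trans to CO2Me), the usual outcome for aryl halides and triflates with itaconates.

Step 7
Reactants: 8 (3E)-4-[6-(tert-butoxycarbonyl)-2-oxo-2H-pyran-3-yl]-3-(methoxycarbonyl)but-3-enoic acid; 9 3,4-dihydroxybenzaldehyde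
Product: 14 racemic trans-1-(6-carboxy-2-oxo-2H-pyran-3-yl)-6,7-dihydroxy-2-(methoxycarbonyl)-1,2-dihydronaphthalene-3-carboxylic acid, via silylated aldehyde 10 (not isolated), via bis-silyl ketene acetal 11 (not isolated), via silylated aldol adduct 12 (not isolated), via E,E-diene diacid 13 (not isolated)
Conditions: TMSOTf (6 equiv), iPr2NEt (6 equiv), CH2Cl2, 0 °C to rt; then TfOH (10 equiv), 0 °C to rt; H2O work-up (Ar throughout)
Reagents that add atoms: none
Why: Proposed new method: TMSOTf/iPr2NEt should silylate the phenols of 9 (giving 10) and the acid of 8 and enolise the silyl ester to the bis-silyl ketene acetal 11, whose Mukaiyama aldol addition through its alpha-carbon to 10 gives 12. TfOH should then ionise the para-silyloxybenzylic C–O bond (future C4) to a quinone-methide-type cation, loss of the adjacent proton gives the (E,E)-diene 13, the catechol carbon para to the C6 oxygen adds to the pyranone-bearing beta-carbon of the protonated methyl acrylate unit, and the tert-butyl ester and silyl groups are shed in the same medium. The closest known reaction types are the TMSOTf/trialkylamine aldol addition of carboxylic acids via bis-silyl ketene acetals, the triflic acid cyclisation of 2,3-bis(arylidene)succinates to trans-1-aryl-1,2-dihydronaphthalenes and the superacid hydroarylation of heteroaryl-substituted acrylic acids; new are their union in one flask and a 2-pyranone in place of the electron-rich aryl group. The six-membered ring closes by a 6-endo-trig Friedel–Crafts conjugate addition, the polar counterpart of a 6π-electrocyclisation of the aryl-triene C8a=C4a–C4=C3–C2=C1. C1 is created in this bond formation without facial bias (racemate), and C2 is set by protonation of the resulting ester enol, giving the thermodynamic trans arrangement reachable by reversible enolisation in TfOH. The step needs alpha- over gamma-attack in the aldol (gamma is the hindered carbon bearing the pyranone, and attack there would break the pyranonylidene-acrylate conjugation), closure para and not ortho to the C6 oxygen (the ortho site is flanked on both sides), and the catechol ring as the only nucleophile (the pyranone ring is electron-poor and, once protonated, makes C1 the acceptor).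

Step 8
Reactants: 14 racemic trans-1-(6-carboxy-2-oxo-2H-pyran-3-yl)-6,7-dihydroxy-2-(methoxycarbonyl)-1,2-dihydronaphthalene-3-carboxylic acid
Product: 15 (1R,2R)-1-(6-carboxy-2-oxo-2H-pyran-3-yl)-6,7-dihydroxy-2-(methoxycarbonyl)-1,2-dihydronaphthalene-3-carboxylic acid (target)
Conditions: preparative HPLC, quinine tert-butylcarbamate anion-exchange chiral stationary phase, MeOH/AcOH/NH4OAc
Reagents that add atoms: none
Why: Resolution by chiral anion-exchange chromatography: the enantiomeric acids form diastereomeric ion pairs with the immobilised quinine carbamate selector and should elute apart with no stereocentre touched; the (1R,2R) fraction is to be identified by electronic circular dichroism.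

**Compound list**
1 | mucic acid (galactaric acid, meso) | OC(=O)[C@H](O)[C@@H](O)[C@@H](O)[C@H](O)C(=O)O | starting material
2 | 3-acetoxy-2-oxo-2H-pyran-6-carboxylic acid | CC(=O)Oc1ccc(C(=O)O)oc1=O | intermediate
3 | 3-hydroxy-2-oxo-2H-pyran-6-carboxylic acid | O=C(O)c1ccc(O)c(=O)o1 | intermediate
4 | tert-butyl 3-hydroxy-2-oxo-2H-pyran-6-carboxylate | CC(C)(C)OC(=O)c1ccc(O)c(=O)o1 | intermediate
5 | tert-butyl 2-oxo-3-{[(trifluoromethyl)sulfonyl]oxy}-2H-pyran-6-carboxylate | CC(C)(C)OC(=O)c1ccc(OS(=O)(=O)C(F)(F)F)c(=O)o1 | intermediate
6 | dimethyl itaconate | C=C(CC(=O)OC)C(=O)OC | starting material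
7 | 3-(methoxycarbonyl)but-3-enoic acid (1-methyl hydrogen itaconate) | C=C(CC(=O)O)C(=O)OC | intermediate
8 | (3E)-4-[6-(tert-butoxycarbonyl)-2-oxo-2H-pyran-3-yl]-3-(methoxycarbonyl)but-3-enoic acid | COC(=O)/C(CC(=O)O)=C/c1ccc(C(=O)OC(C)(C)C)oc1=O | intermediate
9 | 3,4-dihydroxybenzaldehyde | O=Cc1ccc(O)c(O)c1 | starting material
10 | 3,4-bis(trimethylsilyloxy)benzaldehyde | O=Cc1ccc(O[Si](C)(C)C)c(O[Si](C)(C)C)c1 | intermediate
11 | tert-butyl 3-[(1E)-2-(methoxycarbonyl)-4,4-bis(trimethylsilyloxy)buta-1,3-dien-1-yl]-2-oxo-2H-pyran-6-carboxylate | COC(=O)/C(C=C(O[Si](C)(C)C)O[Si](C)(C)C)=C/c1ccc(C(=O)OC(C)(C)C)oc1=O | intermediate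
12 | trimethylsilyl (3E)-2-{[3,4-bis(trimethylsilyloxy)phenyl](trimethylsilyloxy)methyl}-4-[6-(tert-butoxycarbonyl)-2-oxo-2H-pyran-3-yl]-3-(methoxycarbonyl)but-3-enoate (diastereomer mixture) | COC(=O)/C(=C/c1ccc(C(=O)OC(C)(C)C)oc1=O)C(C(=O)O[Si](C)(C)C)C(O[Si](C)(C)C)c1ccc(O[Si](C)(C)C)c(O[Si](C)(C)C)c1 | intermediate
13 | (2E,3E)-3-[(6-carboxy-2-oxo-2H-pyran-3-yl)methylidene]-2-[(3,4-dihydroxyphenyl)methylidene]-4-methoxy-4-oxobutanoic acid | COC(=O)/C(=C/c1ccc(C(=O)O)oc1=O)/C(C(=O)O)=C\c1ccc(O)c(O)c1 | intermediate
14 | racemic trans-1-(6-carboxy-2-oxo-2H-pyran-3-yl)-6,7-dihydroxy-2-(methoxycarbonyl)-1,2-dihydronaphthalene-3-carboxylic acid (1:1 mixture of the 1R,2R and 1S,2S forms) | COC(=O)[C@H]1C(C(=O)O)=Cc2cc(O)c(O)cc2[C@@H]1c1ccc(C(=O)O)oc1=O.COC(=O)[C@@H]1C(C(=O)O)=Cc2cc(O)c(O)cc2[C@H]1c1ccc(C(=O)O)oc1=O | intermediate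
15 | (1R,2R)-1-(6-carboxy-2-oxo-2H-pyran-3-yl)-6,7-dihydroxy-2-(methoxycarbonyl)-1,2-dihydronaphthalene-3-carboxylic acid | COC(=O)[C@H]1C(C(=O)O)=Cc2cc(O)c(O)cc2[C@@H]1c1ccc(C(=O)O)oc1=O | target

Total step count: 8. Longest linear sequence: 7 steps (steps 1, 2, 3, 4, 6, 7, 8).

**Steps most likely to fail**

Step 7 (carries the label Proposed new method:). The dienol silane may attack through its gamma-carbon, the benzylic cation may be captured intermolecularly by another catechol ring, or ring closure may stall because protonation of the cinnamic acid half drains the catechol ring. The fallback uses known chemistry, sets out from 8 and 9 and returns at 14. Aldehyde 9 is silylated (TBSCl, imidazole, DMF) to 3,4-bis(tert-butyldimethylsilyloxy)benzaldehyde F1. Acid 8 is converted with LDA (2.2 equiv, THF, −78 °C) into its dilithium enediolate, which adds F1 at the alpha-carbon in an Ivanov-type aldol reaction to give the hydroxy acid F2, isolated as a diastereomer mixture. Treatment of F2 with TfOH in CH2Cl2 at 0 °C should bring about dehydration, the acid cyclisation known for bis(alkylidene)succinates and loss of the silyl and tert-butyl groups, giving 14.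

Step 6. Beta-hydride elimination may run towards the CH2CO2H side and give the double-bond isomer, the itaconate may isomerise under the basic conditions, or the triflate may be hydrolysed. The fallback sets out from 5 and returns at 8 by olefination instead of Heck coupling. Triflate 5 is formylated (Pd(OAc)2, 1,3-bis(diphenylphosphino)propane, CO, Et3SiH, Et3N, DMF, 70 °C) to tert-butyl 3-formyl-2-oxo-2H-pyran-6-carboxylate F3. Methyl (diethoxyphosphoryl)acetate is alkylated with tert-butyl bromoacetate (NaH, THF) to 4-tert-butyl 1-methyl 2-(diethoxyphosphoryl)butanedioate F4, whose tert-butyl ester is cleaved with TFA to 3-(diethoxyphosphoryl)-4-methoxy-4-oxobutanoic acid F5. Horner–Wadsworth–Emmons reaction of the disodium salt of F5 (NaH, 2 equiv, THF, 0 °C) with F3 should give 8 as the (E)-isomer.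

Step 8. The phase may discriminate the enantiomers too weakly for preparative loading, or the catechol may oxidise in air during long runs. The fallback sets out from 14 and returns at 15 by classical resolution. Racemate 14 is combined with 1-phenylethylamine (2 equiv, the enantiomer that furnishes the less soluble salt with the (1R,2R)-acid) in EtOH/H2O and this bis(1-phenylethylammonium) salt F6 is fractionally crystallised. Dilute HCl then releases 15.

**Further compounds**
F1 | step 7 | 3,4-bis(tert-butyldimethylsilyloxy)benzaldehyde | O=Cc1ccc(O[Si](C)(C)C(C)(C)C)c(O[Si](C)(C)C(C)(C)C)c1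
F2 | step 7 | (3E)-2-{[3,4-bis(tert-butyldimethylsilyloxy)phenyl](hydroxy)methyl}-4-[6-(tert-butoxycarbonyl)-2-oxo-2H-pyran-3-yl]-3-(methoxycarbonyl)but-3-enoic acid (diastereomer mixture) | COC(=O)/C(=C/c1ccc(C(=O)OC(C)(C)C)oc1=O)C(C(=O)O)C(O)c1ccc(O[Si](C)(C)C(C)(C)C)c(O[Si](C)(C)C(C)(C)C)c1
F3 | step 6 | tert-butyl 3-formyl-2-oxo-2H-pyran-6-carboxylate | CC(C)(C)OC(=O)c1ccc(C=O)c(=O)o1
F4 | step 6 | 4-tert-butyl 1-methyl 2-(diethoxyphosphoryl)butanedioate | CCOP(=O)(OCC)C(CC(=O)OC(C)(C)C)C(=O)OC
F5 | step 6 | 3-(diethoxyphosphoryl)-4-methoxy-4-oxobutanoic acid | CCOP(=O)(OCC)C(CC(=O)O)C(=O)OC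
F6 | step 8 | bis(1-phenylethylammonium) (1R,2R)-1-(6-carboxylato-2-oxo-2H-pyran-3-yl)-6,7-dihydroxy-2-(methoxycarbonyl)-1,2-dihydronaphthalene-3-carboxylate (configuration of the amine not encoded in the SMILES) | COC(=O)[C@H]1C(C(=O)[O-])=Cc2cc(O)c(O)cc2[C@@H]1c1ccc(C(=O)[O-])oc1=O.CC([NH3+])c1ccccc1.CC([NH3+])c1ccccc1
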